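**Assumptions.** The target has no stereocentres and the prenyl alkene has no E/Z isomerism, so it is achiral and no enantiocontrol is needed. Reagents that are not skeleton building blocks are given by name and SMILES in each step and are not numbered.

**Retrosynthetic overview**
1. Target 9 ⇐ selective O-demethylation of the methoxy group flanking the N-oxide in pyrazine N-oxide 8 (the N⁺–O⁻/OMe pair is a masked cyclic hydroxamic acid).
2. The CH2–C3(indole) bond of 8 ⇐ new Cu(II)-mediated oxidative coupling of the methyl group next to the N-oxide in 4 with unprotected 7-prenylindole 7.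
3. N-oxide 4 ⇐ mono-N-oxidation of centrosymmetric 2,5-dimethoxy-3,6-dimethylpyrazine 3 (both N atoms equivalent, so no regiochemistry issue) ⇐ aromatised bis-lactim ether of cyclo(Ala-Ala) 1.
4. 7-Prenylindole 7 ⇐ 7-bromoindole 5 + prenyl bromide 6.
5. Ring order: the pyrazine ring comes from the purchased diketopiperazine and the indole is purchased; no ring is formed late.

**Route**

Step 1
Reactants: 1, (3S,6S)-3,6-dimethylpiperazine-2,5-dione [cyclo(L-Ala-L-Ala)]
Product: 2, (3S,6S)-2,5-dimethoxy-3,6-dimethyl-3,6-dihydropyrazine (bis-lactim ether)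
Conditions: Me3OBF4 (2.5 equiv), CH2Cl2, rt, 72 h; cold aq. NaHCO3
Reagents that add atoms: trimethyloxonium tetrafluoroborate, C[O+](C)C.F[B-](F)(F)F
Why: Lactam O-methylation with Meerwein's salt (Schöllkopf bis-lactim ether formation); the two stereocentres are irrelevant because they are removed in step 2.

Step 2
Reactants: 2, bis-lactim ether
Product: 3, 2,5-dimethoxy-3,6-dimethylpyrazine
Conditions: DDQ (1.1 equiv), toluene, rt → 60 °C
Reagents that add atoms: none
Why: DDQ dehydrogenation of the 3,6-dihydropyrazine, driven by aromatisation.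

Step 3
Reactants: 3, 2,5-dimethoxy-3,6-dimethylpyrazine
Product: 4, 2,5-dimethoxy-3,6-dimethylpyrazine 1-oxide (N-oxide flanked by C2–OMe and C6–CH3)
Conditions: mCPBA (1.1 equiv), CH2Cl2, 0 °C → rt; aq. Na2SO3/NaHCO3
Reagents that add atoms: mCPBA, OOC(=O)c1cccc(Cl)c1 (adds O)
Why: Peracid N-oxidation; either N gives the same mono-N-oxide, and the first N-oxide deactivates the ring towards a second oxidation. No alkene or indole is present yet.

Step 4
Reactants: 5, 7-bromo-1H-indole; 6, prenyl bromide (1-bromo-3-methylbut-2-ene)
Product: 7, 7-(3-methylbut-2-en-1-yl)-1H-indole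
Conditions: KH (1.1 equiv), THF, 0 °C; t-BuLi (2.1 equiv), −78 °C; 6 (1.05 equiv), −78 → 0 °C
Reagents that add atoms: prenyl bromide (6), CC(C)=CCBr
Why: N–H deprotonation then Br/Li exchange (N-potassio-7-lithioindole dianion protocol) and SN2 allylation of the aryllithium at the primary carbon of prenyl bromide.

Step 5
Reactants: 4, 2,5-dimethoxy-3,6-dimethylpyrazine 1-oxide; 7, 7-prenyl-1H-indole (2.0 equiv, excess recovered)
Product: 8, 2,5-dimethoxy-3-methyl-6-{[7-(3-methylbut-2-en-1-yl)-1H-indol-3-yl]methyl}pyrazine 1-oxide
Conditions: LiHMDS (3.3 equiv), THF, −78 °C, 30 min; Cu(II) 2-ethylhexanoate (2.2 equiv), −78 °C → rt; aq. NH4Cl/NH3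
Reagents that add atoms: none (both partners are the reactants; base and Cu(II) leave no atoms)
Why: Proposed new method: Cu(II)-mediated oxidative heterocoupling of lithium indolide with the lateral "aza-enolate" anion formed by deprotonating the methyl group next to N⁺–O⁻. Only the C6 methyl is acidified by the adjacent N-oxide, and its N–O oxygen binds Li/Cu like an enolate oxygen. Inner-sphere one-electron oxidation gives a nitroxide-stabilised picolyl-type radical, which is captured at C3 of the Cu-bound indolide; a second Cu(II) oxidation and tautomerisation restore the indole. The N–O bond is kept because the oxygen is never activated as a leaving group, and the remote prenyl alkene and free N–H are tolerated. The closest known reaction is the Cu(II)-mediated direct oxidative coupling of free-NH indoles at C3 with carbonyl enolates.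

Step 6
Reactants: 8, coupled pyrazine N-oxide
Product: 9, astepyrazinoxide, 1-hydroxy-5-methoxy-3-methyl-6-{[7-(3-methylbut-2-en-1-yl)-1H-indol-3-yl]methyl}pyrazin-2(1H)-one
Conditions: LiCl (5 equiv), DMF, 85 °C, N2 sweep; aq. citric acid to pH 4
Reagents that add atoms: none (CH3 leaves as MeCl; H from work-up)
Why: Krapcho-type halide SN2 O-demethylation; only the methoxy flanking N⁺–O⁻ releases a stabilised cyclic hydroxamate anion, so the C5–OMe (an ordinary 2-methoxypyrazine ether) remains, and the neutral non-acidic conditions spare the indole and prenyl alkene.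

**Compound list**
1 | (3S,6S)-3,6-dimethylpiperazine-2,5-dione, cyclo(L-Ala-L-Ala) | C[C@@H]1NC(=O)[C@H](C)NC1=O | starting material
2 | (3S,6S)-2,5-dimethoxy-3,6-dimethyl-3,6-dihydropyrazine | C[C@@H]1N=C(OC)[C@H](C)N=C1OC | intermediate
3 | 2,5-dimethoxy-3,6-dimethylpyrazine | COc1nc(C)c(OC)nc1C | intermediate
4 | 2,5-dimethoxy-3,6-dimethylpyrazine 1-oxide | COc1nc(C)c(OC)[n+]([O-])c1C | intermediate
5 | 7-bromo-1H-indole | Brc1cccc2cc[nH]c12 | starting material
6 | prenyl bromide (1-bromo-3-methylbut-2-ene) | CC(C)=CCBr | starting material
7 | 7-(3-methylbut-2-en-1-yl)-1H-indole | CC(C)=CCc1cccc2cc[nH]c12 | intermediate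
8 | 2,5-dimethoxy-3-methyl-6-{[7-(3-methylbut-2-en-1-yl)-1H-indol-3-yl]methyl}pyrazine 1-oxide | COc1nc(C)c(OC)[n+]([O-])c1Cc1c[nH]c2c(CC=C(C)C)cccc12 | intermediate
9 | astepyrazinoxide | COc1nc(C)c(=O)n(O)c1Cc1c[nH]c2c(CC=C(C)C)cccc12 | target

**Totals**
Total steps: 6. Longest linear sequence: 5 steps (1 → 2 → 3 → 4 → 8 → 9), with a one-step branch (5 + 6 → 7).

**Three steps most likely to fail, with fallbacks**
- **Step 5 (proposed new coupling).** Risks are homodimerisation of either anion, reaction at the other methyl, and low conversion. Fallback with known chemistry and reversed polarity: lateral lithiation of 4 (LDA, THF, −78 °C) and chlorination with C2Cl6 to give the 6-(chloromethyl) N-oxide, then C3-selective Friedel–Crafts alkylation of unprotected 7 (Zn(OTf)2, i-Pr2NEt, Bu4NI, toluene, rt) to give 8.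
- **Step 6 (selective demethylation to the hydroxamic acid).** Risks are methyl transfer back onto N–O (giving the N-methoxy isomer), partial loss of the C5–OMe, and incomplete reaction. Fallback that changes the protecting-group strategy: unmask the hydroxamic acid early on robust 4 (aq. HCl hydrolysis of the 2-methoxy N-oxide), protect N–OH as the SEM ether, carry out the C6-methyl/indole union on that pyrazinone, and finish with fluoride or MgBr2·OEt2 SEM removal.
- **Step 3 (mono-N-oxidation next to an OMe).** Risks are sluggish oxidation, over-oxidation to the 1,4-dioxide, and thermal O→O methyl migration. Fallback: convert 1 with POCl3 to 2,5-dichloro-3,6-dimethylpyrazine, N-oxidise that with CF3CO3H (or K2S2O8/H2SO4) to the 1-oxide, then displace both chlorides with NaOMe/MeOH (SNAr) to reach 4.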